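The readings stem from a simulated flask with constants of no real substance.

Take the time of reading first and set it on a clock that counts catalyst. The flask stands at 12.0 h on the catalyst clock, which is hours times loading divided by the summer run's loading. Assume that starting material follows this clock, although both earlier runs share one loading and cannot test it.

all flasks: starting material 0.40 M; free catalyst 1 mol%; added ligand 5.2 mM
- summer: reagent 5 equiv; scavenger 1.4 equiv; run made earlier
- dusk: reagent 5 equiv; scavenger 2.2 equiv; run made earlier
- flask: reagent 5.00 equiv; scavenger 1.00 equiv; time 12 h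

| run | time / h | starting material / % | product / % |
|---|---|---|---|
| summer | 1.00 | 88.0 | 13.0 |
| summer | 2.00 | 76.3 | 23.2 |
| summer | 2.50 | 70.8 | 27.9 |
| summer | 4.00 | 55.0 | 44.1 |
| summer | 6.00 | 35.4 | 61.7 |
| summer | 10.0 | 8.4 | 90.1 |
| summer | 15.0 | 0.5 | 100.5 |
| dusk | 0.833 | 89.5 | 8.2 |
| dusk | 2.00 | 77.1 | 23.0 |
| dusk | 4.00 | 55.3 | 44.7 |
| dusk | 6.00 | 37.0 | 62.7 |
| dusk | 8.00 | 20.0 | 79.1 |
| dusk | 12.0 | 2.6 | 96.0 |
| dusk | 15.0 | 0.1 | 99.6 |

(readings scatter by 0.5 percentage points)

1. part of the starting material that has reacted at 12 h
2. share of the unused reagent that is free and not bound as idle adduct, at 12 h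

- the earlier runs do not show how much of reagent is bound; that part of a forecast is a guess

Summer and dusk read 55.0% and 55.3% of starting material at 4.00 h, so carry the summer curve over to the flask, accepting that the flask is charged with less scavenger than either run.

Now build a bracket from the fractional fall: the logarithm of the ratio of two readings, divided by the hours between them (an apparent first-order constant). In the summer run it reads 0.360 h⁻¹ from 6.00 h to 10.0 h, then 0.564 h⁻¹ up to 15.0 h, so it reads larger in the later stretch of that run.

Take the last 2.00 h of the clock from the reading at 10.0 h. This is my own estimate, not a proven limit: the smaller fall gives the lower edge of the bracket, 95.9% reacted. The larger gives the upper edge, 97.3%, and that edge is soft, resting on a summer reading of 0.5% with a scatter of 0.5 percentage points.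

The forecast gives 96.5%, inside this bracket, and 93% for free reagent, noting that “this is a guess”.

The flask gives 96.9% reacted and 99.2% of the unused reagent free.

    starting material + free catalyst → catalyst intermediate A (k = 3.90 L mol⁻¹ min⁻¹)
    reagent + catalyst intermediate A → catalyst intermediate B (k = 0.180 L mol⁻¹ min⁻¹)
    catalyst intermediate B ⇌ released group + catalyst intermediate C (K = 19.0 M, k = 1.80 min⁻¹)
    catalyst intermediate C → free catalyst + product (k = 1.20 min⁻¹)
    reagent + released group ⇌ idle adduct, settled at all times (K = 0.570 L mol⁻¹)
    scavenger + released group → scavenged by-product (k = 0.290 L mol⁻¹ min⁻¹)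
    free catalyst + added ligand ⇌ idle complex (K = 59.0 L mol⁻¹, k = 6.80 L mol⁻¹ min⁻¹)

The reacted share lies inside the bracket, and the flask still holds 9.99% of its scavenger at 12.0 h. Run the clock once more for the neighbour with 0.4 mol% of free catalyst: it stands at 4.80 h, between the summer readings at 4.00 h and 6.00 h. Straight interpolation there leaves 47.2% of starting material, and that neighbour holds 47.5% at 12.0 h.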